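**Plan**

- Retrosynthesis: (a) the bond from pyridine C3 to the first carbon of the decyl chain is cut (Negishi coupling), leaving a C3–Cl handle. (b) The ring bonds C2–C3 and C3–C4 are cut, which removes C3 as dichlorocarbene and contracts the pyridine to 3-decanoylpyrrole. (c) The pyrrole C3–acyl bond is cut (Friedel–Crafts acylation).
- Enabling feature: pyridine atoms N1, C2, C4, C5 and C6, with the decanoyl group on C5, are the five ring atoms of a 3-acylpyrrole. C3, the one ring atom missing, lies between C2 and C4 on the side remote from the acyl group.
- Forward: the pyrrole ring is bought, acylated at C3 and freed at nitrogen. The six-membered ring then arises by one-carbon ring expansion. The decyl chain is joined last at the chlorine carried by the inserted carbon.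
- Stereochemistry: the target has no stereocentre and no stereogenic double bond, so nothing has to be set.

Key step: step 3

Remark: intermediate 6 is racemic with a forced cis ring fusion; its SMILES shows one enantiomer, and both stereocentres disappear within the same step.

**Route**

Step 1
Reactants: 1 1-(phenylsulfonyl)-1H-pyrrole; 2 decanoyl chloride
Product: 3 1-[1-(phenylsulfonyl)-1H-pyrrol-3-yl]decan-1-one
Conditions: AlCl3 (1.5 equiv), CH2Cl2, 0 °C to rt; ice-water quench
Reagents that add atoms: none
Why: Friedel–Crafts acylation, in which the acyl chloride–AlCl3 complex attacks the N-sulfonylpyrrole at C3 (the known outcome with this hard Lewis acid in excess), while the electron-withdrawing sulfonyl group suppresses oligomerisation and a second acylation.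

Step 2
Reactants: 3 1-[1-(phenylsulfonyl)-1H-pyrrol-3-yl]decan-1-one
Product: 4 1-(1H-pyrrol-3-yl)decan-1-one
Conditions: NaOH (5 M aq.), 1,4-dioxane, rt; then aq. NH4Cl
Reagents that add atoms: none
Why: Alkaline hydrolysis of an N-sulfonylpyrrole, in which hydroxide attacks sulfur and the acyl-stabilised pyrrolide departs as a good leaving group, the ketone being inert under these mild conditions.

Step 3
Reactants: 4 1-(1H-pyrrol-3-yl)decan-1-one; 5 chloroform
Product: 7 1-(5-chloropyridin-3-yl)decan-1-one, via gem-dichlorocyclopropane adduct 6 (not isolated)
Conditions: CHCl3 (reagent and solvent), 50% aq. NaOH (added in portions), BnEt3NCl (5 mol%), vigorous stirring, 0 °C to rt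
Reagents that add atoms: none
Why: Hydroxide deprotonates chloroform at the phase boundary and the trichloromethyl anion sheds chloride to give dichlorocarbene, which adds [2+1] across the C4=C5 bond of pyrrole 4 (free or as its pyrrolide) to form the cis-fused dichlorocyclopropane 6; the nitrogen lone pair then drives disrotatory cleavage of the shared C4–C5 bond with departure of the endo chloride, and loss of the N–H proton leaves pyridine 7, in which the inserted carbon is bonded to the former C5 and C4 (new pyridine bonds C2–C3 and C3–C4) and keeps one chlorine. The closest known reaction is the Ciamician–Dennstedt rearrangement of pyrroles to 3-chloropyridines, run here with phase-transfer carbene generation. The three-membered ring closes by cheletropic [2+1] addition (from the pyrrolide, C5 attack followed by 3-exo-trig closure onto C4 leads to the same adduct), whereas the six-membered ring does not close but arises by two-electron electrocyclic opening of the cyclopropane, so the five-membered ring grows by one atom. The two stereocentres of 6 are cis by necessity and are erased on aromatisation, so no stereocontrol is called for. The step needs site selectivity between the two pyrrole double bonds and chemoselectivity for carbon insertion over Reimer–Tiemann formylation and N-attack: the decanoyl group withdraws density from C2=C3 through the vinylogous amide N1–C2=C3–C=O and leaves C4=C5 as the enamine-like, more nucleophilic bond (the same bias that sends electrophiles to C5 of 3-acylpyrroles), so the carbon enters on the far side and the 3,5-pattern results, while keeping the carbene in the organic phase away from bulk hydroxide curbs formylation. The ketone of 4 is masked as part of the delocalised pyrrolide and resists enolisation and trichloromethyl-anion addition, and the run would be stopped short of full conversion to spare the more electrophilic ketone of 7.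

Step 4
Reactants: 8 1-bromodecane
Product: 9 decylzinc bromide (solution in DMA, titrated by iodolysis and used directly)
Conditions: Zn dust (1.5 equiv), I2 (5 mol%), DMA, 80 °C
Reagents that add atoms: zinc, [Zn]
Why: Direct oxidative insertion of iodine-activated zinc into a primary alkyl bromide in a polar aprotic solvent, the standard preparation of an unfunctionalised alkylzinc bromide.

Step 5
Reactants: 7 1-(5-chloropyridin-3-yl)decan-1-one; 9 decylzinc bromide
Product: 10 1-(5-decylpyridin-3-yl)decan-1-one
Conditions: Pd(P(t-Bu)3)2 (2 mol%), THF/DMA, 65 °C
Reagents that add atoms: none
Why: Negishi cross-coupling, in which zerovalent palladium bearing the bulky, electron-rich P(t-Bu)3 inserts into the C–Cl bond of the electron-poor chloropyridine, the primary alkylzinc transmetalates and reductive elimination outruns β-hydride elimination, while the organozinc halide neither adds to nor enolises the ketone.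

**Compound list**

1 | 1-(phenylsulfonyl)-1H-pyrrole | O=S(=O)(c1ccccc1)n1cccc1 | starting material
2 | decanoyl chloride | CCCCCCCCCC(=O)Cl | starting material
3 | 1-[1-(phenylsulfonyl)-1H-pyrrol-3-yl]decan-1-one | CCCCCCCCCC(=O)c1ccn(S(=O)(=O)c2ccccc2)c1 | intermediate
4 | 1-(1H-pyrrol-3-yl)decan-1-one | CCCCCCCCCC(=O)c1cc[nH]c1 | intermediate
5 | chloroform | ClC(Cl)Cl | starting material
6 | rac-1-[(1R,5S)-6,6-dichloro-2-azabicyclo[3.1.0]hex-3-en-4-yl]decan-1-one (cis-fused, one enantiomer drawn) | CCCCCCCCCC(=O)C1=CN[C@@H]2[C@H]1C2(Cl)Cl | intermediate (not isolated)
7 | 1-(5-chloropyridin-3-yl)decan-1-one | CCCCCCCCCC(=O)c1cncc(Cl)c1 | intermediate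
8 | 1-bromodecane | CCCCCCCCCCBr | starting material
9 | decylzinc bromide | CCCCCCCCCC[Zn]Br | intermediate
10 | 1-(5-decylpyridin-3-yl)decan-1-one | CCCCCCCCCCc1cncc(C(=O)CCCCCCCCC)c1 | target

**Count and risks**

Total steps: 5. Longest linear sequence: 4 steps (steps 1, 2, 3 and 5); step 4 is a one-step side branch.

Steps most likely to fail, riskiest first:

1. Step 3. The carbene or its trichloromethyl anion precursor may be consumed by formylation at C5, C2 or nitrogen instead of cyclopropanation. Insertion may also stray to the acyl-bearing side, or base may attack the ketone of the product, so that too little ring-expanded material forms. Fallback, setting out from 2 and returning at 7: decanoyl chloride 2 would be treated with N,O-dimethylhydroxylamine hydrochloride and Et3N in CH2Cl2 at 0 °C to give N-methoxy-N-methyldecanamide F1. Separately, purchased 3-bromo-5-chloropyridine (Clc1cncc(Br)c1) would undergo selective bromine–magnesium exchange with i-PrMgCl·LiCl in THF at −15 °C to give (5-chloropyridin-3-yl)magnesium chloride F2. Addition of F2 to F1 (Weinreb ketone synthesis, the chelated tetrahedral adduct preventing over-addition) and aqueous NH4Cl work-up should give 7 without any ring expansion.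

2. Step 5. Oxidative addition into the C–Cl bond may be slow, and the decylpalladium intermediate may undergo β-hydride elimination, leading to hydrodechlorination. The zinc reagent may also be quenched by proton sources before it transmetalates. Fallback, setting out from 7 and returning at 10: purchased 1-decene (C=CCCCCCCCC) would be hydroborated with 9-BBN in THF to give 9-decyl-9-borabicyclo[3.3.1]nonane F3. F3 would then be coupled with 7 in a B-alkyl Suzuki–Miyaura reaction (Pd(OAc)2, SPhos, K3PO4, THF/H2O, 65 °C) to give 10.

3. Step 1. Site selectivity may erode: acylation at C2, or acid-mediated equilibration between the isomers when the amount or quality of AlCl3 or the order of addition is off, would give regioisomers that lead on to a wrong pyridine. Fallback, setting out from 2 and returning at 4: purchased 1-(triisopropylsilyl)pyrrole (CC(C)[Si](C(C)C)(C(C)C)n1cccc1), whose bulky silyl group screens both alpha positions, would be acylated with 2 and AlCl3 in CH2Cl2 at 0 °C to give 1-[1-(triisopropylsilyl)-1H-pyrrol-3-yl]decan-1-one F4. Desilylation with tetrabutylammonium fluoride in THF at rt should then give 4.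

**Further compounds**

F1 | step 3 | N-methoxy-N-methyldecanamide | CCCCCCCCCC(=O)N(C)OC
F2 | step 3 | (5-chloropyridin-3-yl)magnesium chloride | Clc1cncc([Mg]Cl)c1
F3 | step 5 | 9-decyl-9-borabicyclo[3.3.1]nonane | CCCCCCCCCCB1C2CCCC1CCC2
F4 | step 1 | 1-[1-(triisopropylsilyl)-1H-pyrrol-3-yl]decan-1-one | CCCCCCCCCC(=O)c1ccn([Si](C(C)C)(C(C)C)C(C)C)c1
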